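**Retrosynthetic overview**

- The tertiary cyclopentanol comes last, by hydration of an exocyclic methylene; the tetrasubstituted enone comes from a 1,3-oxidative transposition of a tertiary allylic alcohol.
- That alcohol is the union point (C–C bond between the ethylene bridge and the seven-membered ring): a left-half alkyllithium adds to a right-half bicyclic 2-methylcycloheptenone.
- Left half: oxepane and cyclohexane form together in one epoxide-opening cascade of a Shi-derived diepoxide ending on a regiodefined enol silane; equatorial methyl addition then gives the axial tertiary alcohol.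
- Right half: the cyclopentane is cyclopent-2-enone; a six-membered ring is annulated asymmetrically with a gem-dimethyl silyloxydiene (new step), then enlarged by one carbon to the α-methyl cycloheptenone.
- Ring order: oxepane + cyclohexane (left) ∥ cyclohexene → cycloheptenone on the cyclopentane (right) → union → enone → carbinol.

Assumption: 4-methylpent-1-en-3-one, the D-fructose-derived Shi ketone and both antipodes of the chiral acid catalyst of step 7 are taken as purchasable.

**Step 1**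
Reactants: 1 geranylacetone, (5E)-6,10-dimethylundeca-5,9-dien-2-one
Product: 2 (5R,6R,9R)-5,6:9,10-diepoxy-6,10-dimethylundecan-2-one
Conditions: D-fructose-derived Shi ketone (0.5 equiv), KHSO5 (as 2KHSO5·KHSO4·K2SO4), K2CO3, Bu4NHSO4, MeCN–CH2(OMe)2–aq. Na2B4O7 buffer, 0 °C
Reagents that add atoms: potassium peroxymonosulfate, [K+].[O-]S(=O)(=O)OO
Why: Shi asymmetric epoxidation, in which the chiral dioxirane attacks both electron-rich trisubstituted alkenes through the spiro transition state from the same enantioface, setting C5, C6 and C9 as R (the first stereocentres) and leaving the methyl ketone alone.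

**Step 2**
Reactants: 2 (5R,6R,9R)-5,6:9,10-diepoxy-6,10-dimethylundecan-2-one
Product: 5 (6R,7R,10R)-6,7:10,11-diepoxy-7,11-dimethyldodec-1-en-3-one, via Mannich base 3 (not isolated), via methiodide 4 (not isolated)
Conditions: LiN(i-Pr)2, THF, −78 °C; CH2=NMe2+ I−, −78 → 0 °C; then MeI, CH2Cl2, rt; then aq. NaHCO3
Reagents that add atoms: Eschenmoser's salt (N,N-dimethylmethyleneiminium iodide), C=[N+](C)C.[I-]
Why: Kinetic enolisation at the methyl group, Mannich alkylation, then quaternisation and E1cB elimination give the vinyl ketone under conditions the trisubstituted epoxides tolerate (no stereocentre is made or touched).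

**Step 3**
Reactants: 5 (6R,7R,10R)-6,7:10,11-diepoxy-7,11-dimethyldodec-1-en-3-one
Product: 6 tert-butyl{[(3Z,7R,8R,11R)-7,8:11,12-diepoxy-8,12-dimethyl-1-(phenylsulfanyl)tridec-3-en-4-yl]oxy}dimethylsilane
Conditions: LiCu(CH2SPh)2, THF, −78 °C; then t-BuMe2SiCl, HMPA, −78 → 0 °C
Reagents that add atoms: lithium bis(phenylthiomethyl)cuprate, [Li+].c1ccccc1SC[Cu-]CSc1ccccc1; tert-butyldimethylsilyl chloride, CC(C)(C)[Si](C)(C)Cl
Why: Organocuprate conjugate addition to the s-cis vinyl ketone followed by O-silylation of the enolate fixes the enol silane regiochemistry (Z) and brings in the thioether that later becomes the carbanion.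

**Step 4**
Reactants: 6 tert-butyl{[(3Z,7R,8R,11R)-7,8:11,12-diepoxy-8,12-dimethyl-1-(phenylsulfanyl)tridec-3-en-4-yl]oxy}dimethylsilane
Product: 7 (3R,5aR,6R,9aR)-3-(tert-butyldimethylsilyloxy)-2,2,5a-trimethyl-6-[2-(phenylsulfanyl)ethyl]-3,4,5,5a,6,8,9,9a-octahydro-1-benzoxepin-7(2H)-one
Conditions: t-BuMe2SiOTf (0.2 equiv), 2,6-di-tert-butyl-4-methylpyridine, CH2Cl2, −78 °C
Reagents that add atoms: none
Why: Silyl-triflate-triggered tandem oxa-/carbacyclisation (epoxide-opening cascade): the internal epoxide oxygen opens the silylated terminal epoxide at its tertiary carbon (oxepane, C3 retained), and the enol silane opens the resulting epoxonium at its tertiary carbon with inversion through a chair, giving the trans ring fusion and the equatorial side chain while the enol silyl group is passed to the next epoxide.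

**Step 5**
Reactants: 7 (3R,5aR,6R,9aR)-3-(tert-butyldimethylsilyloxy)-2,2,5a-trimethyl-6-[2-(phenylsulfanyl)ethyl]-3,4,5,5a,6,8,9,9a-octahydro-1-benzoxepin-7(2H)-one
Product: 8 (3R,5aR,6R,7S,9aR)-3-(tert-butyldimethylsilyloxy)-2,2,5a,7-tetramethyl-6-[2-(phenylsulfanyl)ethyl]decahydro-1-benzoxepin-7-ol
Conditions: MeMgBr, CeCl3, THF, −78 → 0 °C
Reagents that add atoms: methylmagnesium bromide, C[Mg]Br
Why: Cerium-mediated Grignard 1,2-addition in which the axial trajectory is blocked by the syn-axial C5a methyl, so methyl enters equatorially and the new hydroxyl is axial (7S).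

**Step 6**
Reactants: 9 4-methylpent-1-en-3-one
Product: 10 tert-butyldimethyl[(4-methylpenta-1,3-dien-3-yl)oxy]silane
Conditions: t-BuMe2SiOTf, Et3N, CH2Cl2, 0 °C
Reagents that add atoms: tert-butyldimethylsilyl trifluoromethanesulfonate, CC(C)(C)[Si](C)(C)OS(=O)(=O)C(F)(F)F
Why: Soft enolisation and O-silylation, where the isopropyl methine is the only enolisable position, so one 2-silyloxydiene with a gem-dimethyl terminus forms.

**Step 7**
Reactants: 10 tert-butyldimethyl[(4-methylpenta-1,3-dien-3-yl)oxy]silane; 11 cyclopent-2-en-1-one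
Product: 13 (3aR,7aR)-5-(tert-butyldimethylsilyloxy)-4,4-dimethyl-2,3,3a,4,7,7a-hexahydro-1H-inden-1-one, via Michael adduct 12 (not isolated)
Conditions: chiral imidodiphosphorimidate Brønsted acid (3 mol%, the antipode that gives the 3aR,7aR adduct), toluene, −60 °C
Reagents that add atoms: none
Why: Proposed new method: the confined strong acid is silylated by diene 10 to a chiral silylium ion pair that activates cyclopent-2-enone, the gem-dimethyl enol-silane terminus adds to the enone β-carbon inside the chiral anion pocket (enantio-determining Mukaiyama–Michael step that makes the quaternary–tertiary bond and sets C3a), and the cyclopentenyl silyl ether so formed closes onto the released vinyl ketone in a second, intramolecular Mukaiyama–Michael step that can only give the cis ring fusion (C7a), the silyl group ending on the cyclohexenyl oxygen; the closest known reaction types are silylium/imidodiphosphorimidate-catalysed Mukaiyama–Michael additions of silyl ketene acetals, cationic oxazaborolidine-catalysed Diels–Alder additions of 2-silyloxybutadienes to cycloalkenones and racemic Lewis-acid double Michael annulations, none of which has been shown enantioselectively with a diene terminus that creates a quaternary carbon.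

**Step 8**
Reactants: 13 (3aR,7aR)-5-(tert-butyldimethylsilyloxy)-4,4-dimethyl-2,3,3a,4,7,7a-hexahydro-1H-inden-1-one
Product: 14 tert-butyl{[(3aR,7aR)-4,4-dimethyl-1-methylidene-2,3,3a,4,7,7a-hexahydro-1H-inden-5-yl]oxy}dimethylsilane
Conditions: Ph3PCH3Br, KOt-Bu, THF, 0 °C → rt
Reagents that add atoms: methyltriphenylphosphonium bromide, C[P+](c1ccccc1)(c1ccccc1)c1ccccc1.[Br-]
Why: Wittig methylenation of the cyclopentanone, with the silyl enol ether inert and the cis fusion (the favoured one for a hydrindan-1-one) kept.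

**Step 9**
Reactants: 14 tert-butyl{[(3aR,7aR)-4,4-dimethyl-1-methylidene-2,3,3a,4,7,7a-hexahydro-1H-inden-5-yl]oxy}dimethylsilane
Product: 16 (3aR,8aR)-4,4,6-trimethyl-1-methylidene-2,3,3a,4,8,8a-hexahydroazulen-5(1H)-one, via chlorocyclopropane 15 (not isolated)
Conditions: CH3CHCl2, n-BuLi, Et2O, −40 °C → rt; then toluene, 80 °C
Reagents that add atoms: 1,1-dichloroethane, CC(Cl)Cl
Why: Halocarbene ring expansion of a silyl enol ether: the chloro(methyl)carbenoid cyclopropanates the electron-rich enol ether in preference to the 1,1-disubstituted alkene, and the endo-chloro adduct opens (siloxy-assisted disrotatory cleavage of the ring-fusion bond, loss of the silyl chloride) to the one-carbon-larger α-methyl enone without touching the stereocentres.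

**Step 10**
Reactants: 8 (3R,5aR,6R,7S,9aR)-3-(tert-butyldimethylsilyloxy)-2,2,5a,7-tetramethyl-6-[2-(phenylsulfanyl)ethyl]decahydro-1-benzoxepin-7-ol; 16 (3aR,8aR)-4,4,6-trimethyl-1-methylidene-2,3,3a,4,8,8a-hexahydroazulen-5(1H)-one
Product: 18 (3R,5aR,6R,7S,9aR)-3-(tert-butyldimethylsilyloxy)-6-{2-[(3aR,8aR)-5-hydroxy-4,4,6-trimethyl-1-methylidene-1,2,3,3a,4,5,8,8a-octahydroazulen-5-yl]ethyl}-2,2,5a,7-tetramethyldecahydro-1-benzoxepin-7-ol (both epimers at the new carbinol carbon), via dilithio species 17 (not isolated)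
Conditions: n-BuLi (1 equiv), THF, −78 °C; lithium 4,4′-di-tert-butylbiphenylide (2 equiv), −78 °C; then 16, −78 → −20 °C; H2O
Reagents that add atoms: none
Why: Reductive lithiation of the primary alkyl phenyl sulfide gives the alkyllithium, which adds 1,2 to the enone carbonyl (no α′ hydrogen to lose), and the new carbinol centre is erased in the next step.

**Step 11**
Reactants: 18 (3R,5aR,6R,7S,9aR)-3-(tert-butyldimethylsilyloxy)-6-{2-[(3aR,8aR)-5-hydroxy-4,4,6-trimethyl-1-methylidene-1,2,3,3a,4,5,8,8a-octahydroazulen-5-yl]ethyl}-2,2,5a,7-tetramethyldecahydro-1-benzoxepin-7-ol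
Product: 19 (3R,5aR,6R,7S,9aR)-3-(tert-butyldimethylsilyloxy)-6-{2-[(3aR,8aR)-4,4,6-trimethyl-1-methylidene-7-oxo-1,2,3,3a,4,7,8,8a-octahydroazulen-5-yl]ethyl}-2,2,5a,7-tetramethyldecahydro-1-benzoxepin-7-ol
Conditions: pyridinium chlorochromate (C5H5NH[CrO3Cl]), 4 Å molecular sieves, CH2Cl2, rt
Reagents that add atoms: none
Why: Dauben–Babler oxidative 1,3-transposition ([3,3] shift of the tertiary allylic chromate, then oxidation) gives the tetrasubstituted enone, the secondary oxygen being silyl-protected and the other tertiary alcohol not oxidisable.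

**Step 12**
Reactants: 19 (3R,5aR,6R,7S,9aR)-3-(tert-butyldimethylsilyloxy)-6-{2-[(3aR,8aR)-4,4,6-trimethyl-1-methylidene-7-oxo-1,2,3,3a,4,7,8,8a-octahydroazulen-5-yl]ethyl}-2,2,5a,7-tetramethyldecahydro-1-benzoxepin-7-ol
Product: 21 (3R,5aR,6R,7S,9aR)-6-{2-[(1R,3aR,8aR)-1-hydroxy-1,4,4,6-tetramethyl-7-oxo-1,2,3,3a,4,7,8,8a-octahydroazulen-5-yl]ethyl}-2,2,5a,7-tetramethyldecahydro-1-benzoxepine-3,7-diol, via silyl ether 20 (not isolated)
Conditions: Co(acac)2 (0.2 equiv), PhSiH3, O2 (1 atm), i-PrOH–THF, rt; then Bu4NF, THF, 50 °C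
Reagents that add atoms: dioxygen, O=O
Why: Mukaiyama hydration, in which hydrogen-atom transfer to the exocyclic 1,1-disubstituted alkene gives a tertiary radical that takes up O2 on the convex face (the side of the two ring-fusion hydrogens) and so sets 1R, the hindered tetrasubstituted enone being spared, after which fluoride removes the silyl ether.

**Compound list**

1 | geranylacetone, (5E)-6,10-dimethylundeca-5,9-dien-2-one | CC(=O)CC/C=C(\C)CCC=C(C)C | starting material
2 | (5R,6R,9R)-5,6:9,10-diepoxy-6,10-dimethylundecan-2-one | CC(=O)CC[C@H]1O[C@]1(C)CC[C@H]1OC1(C)C | intermediate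
3 | (6R,7R,10R)-1-(dimethylamino)-6,7:10,11-diepoxy-7,11-dimethyldodecan-3-one (Mannich base) | CN(C)CCC(=O)CC[C@H]1O[C@]1(C)CC[C@H]1OC1(C)C | intermediate (not isolated)
4 | trimethylammonium iodide of 3 (methiodide) | C[N+](C)(C)CCC(=O)CC[C@H]1O[C@]1(C)CC[C@H]1OC1(C)C.[I-] | intermediate (not isolated)
5 | (6R,7R,10R)-6,7:10,11-diepoxy-7,11-dimethyldodec-1-en-3-one | C=CC(=O)CC[C@H]1O[C@]1(C)CC[C@H]1OC1(C)C | intermediate
6 | tert-butyl{[(3Z,7R,8R,11R)-7,8:11,12-diepoxy-8,12-dimethyl-1-(phenylsulfanyl)tridec-3-en-4-yl]oxy}dimethylsilane | CC(C)(C)[Si](C)(C)O/C(CC[C@H]1O[C@]1(C)CC[C@H]1OC1(C)C)=C\CCSc1ccccc1 | intermediate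
7 | (3R,5aR,6R,9aR)-3-(tert-butyldimethylsilyloxy)-2,2,5a-trimethyl-6-[2-(phenylsulfanyl)ethyl]-3,4,5,5a,6,8,9,9a-octahydro-1-benzoxepin-7(2H)-one | c1ccccc1SCC[C@@H]2[C@@]3(C)CC[C@@H](O[Si](C)(C)C(C)(C)C)C(C)(C)O[C@@H]3CCC2=O | intermediate
8 | (3R,5aR,6R,7S,9aR)-3-(tert-butyldimethylsilyloxy)-2,2,5a,7-tetramethyl-6-[2-(phenylsulfanyl)ethyl]decahydro-1-benzoxepin-7-ol | c1ccccc1SCC[C@@H]2[C@@]3(C)CC[C@@H](O[Si](C)(C)C(C)(C)C)C(C)(C)O[C@@H]3CC[C@]2(C)O | intermediate
9 | 4-methylpent-1-en-3-one | CC(C)C(=O)C=C | starting material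
10 | tert-butyldimethyl[(4-methylpenta-1,3-dien-3-yl)oxy]silane | CC(C)=C(O[Si](C)(C)C(C)(C)C)C=C | intermediate
11 | cyclopent-2-en-1-one | O=C1CCC=C1 | starting material
12 | 4-[(1R)-3-(tert-butyldimethylsilyloxy)cyclopent-2-en-1-yl]-4-methylpent-1-en-3-one | C=CC(=O)C(C)(C)[C@@H]1CCC(O[Si](C)(C)C(C)(C)C)=C1 | intermediate (not isolated)
13 | (3aR,7aR)-5-(tert-butyldimethylsilyloxy)-4,4-dimethyl-2,3,3a,4,7,7a-hexahydro-1H-inden-1-one (cis-fused) | C1=C(O[Si](C)(C)C(C)(C)C)C(C)(C)[C@@H]2CCC(=O)[C@@H]2C1 | intermediate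
14 | tert-butyl{[(3aR,7aR)-4,4-dimethyl-1-methylidene-2,3,3a,4,7,7a-hexahydro-1H-inden-5-yl]oxy}dimethylsilane | C1=C(O[Si](C)(C)C(C)(C)C)C(C)(C)[C@@H]2CCC(=C)[C@@H]2C1 | intermediate
15 | chloro(methyl)carbene adduct of 14 across the silyl enol ether (1-silyloxy-7-chloro-7-methylbicyclo[4.1.0]heptane unit; isomer mixture at the three cyclopropane carbons, ring-fusion centres as in 14) | CC1(Cl)C2C[C@H]3C(=C)CC[C@H]3C(C)(C)C12O[Si](C)(C)C(C)(C)C | intermediate (not isolated)
16 | (3aR,8aR)-4,4,6-trimethyl-1-methylidene-2,3,3a,4,8,8a-hexahydroazulen-5(1H)-one (cis-fused) | O=C1C(C)=CC[C@H]2C(=C)CC[C@H]2C1(C)C | intermediate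
17 | O,C-dilithio derivative of 8 (lithium 7-alkoxide, 2-lithioethyl chain in place of the 2-(phenylsulfanyl)ethyl chain) | [Li]CC[C@@H]2[C@@]3(C)CC[C@@H](O[Si](C)(C)C(C)(C)C)C(C)(C)O[C@@H]3CC[C@]2(C)O[Li] | intermediate (not isolated)
18 | (3R,5aR,6R,7S,9aR)-3-(tert-butyldimethylsilyloxy)-6-{2-[(3aR,8aR)-5-hydroxy-4,4,6-trimethyl-1-methylidene-1,2,3,3a,4,5,8,8a-octahydroazulen-5-yl]ethyl}-2,2,5a,7-tetramethyldecahydro-1-benzoxepin-7-ol (carbinol carbon of the azulene unspecified, both epimers) | CC1=CC[C@H]2C(=C)CC[C@H]2C(C)(C)C1(O)CC[C@@H]3[C@@]4(C)CC[C@@H](O[Si](C)(C)C(C)(C)C)C(C)(C)O[C@@H]4CC[C@]3(C)O | intermediate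
19 | (3R,5aR,6R,7S,9aR)-3-(tert-butyldimethylsilyloxy)-6-{2-[(3aR,8aR)-4,4,6-trimethyl-1-methylidene-7-oxo-1,2,3,3a,4,7,8,8a-octahydroazulen-5-yl]ethyl}-2,2,5a,7-tetramethyldecahydro-1-benzoxepin-7-ol | CC1=C(CC[C@@H]2[C@@]3(C)CC[C@@H](O[Si](C)(C)C(C)(C)C)C(C)(C)O[C@@H]3CC[C@]2(C)O)C(C)(C)[C@@H]2CCC(=C)[C@@H]2CC1=O | intermediate
20 | 3-O-tert-butyldimethylsilyl ether of 21 | CC1=C(CC[C@@H]2[C@@]3(C)CC[C@@H](O[Si](C)(C)C(C)(C)C)C(C)(C)O[C@@H]3CC[C@]2(C)O)C(C)(C)[C@@H]2CC[C@@](C)(O)[C@@H]2CC1=O | intermediate (not isolated)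
21 | (3R,5aR,6R,7S,9aR)-6-{2-[(1R,3aR,8aR)-1-hydroxy-1,4,4,6-tetramethyl-7-oxo-1,2,3,3a,4,7,8,8a-octahydroazulen-5-yl]ethyl}-2,2,5a,7-tetramethyldecahydro-1-benzoxepine-3,7-diol | CC1=C(CC[C@@H]2[C@@]3(C)CC[C@@H](O)C(C)(C)O[C@@H]3CC[C@]2(C)O)C(C)(C)[C@@H]2CC[C@@](C)(O)[C@@H]2CC1=O | target

**Step count**

Total: 12 steps. Longest linear sequence: 8 steps (steps 1–5, then 10–12); the right-half branch is steps 6–9.

**The three steps most likely to fail**

Step 7 (the proposed new annulation). The first Michael step must join a tetrasubstituted enol-silane carbon to the enone, so it may stall at adduct 12, give low enantioselectivity, or oligomerise the vinyl ketone. The fallback uses known chemistry and sets out from 11. A Diels–Alder addition of 11 to the parent diene tert-butyl(buta-1,3-dien-2-yloxy)dimethylsilane F1 (from but-3-en-2-one, t-BuMe2SiOTf, Et3N), catalysed by a triflimide-activated chiral oxazaborolidine (a metal-free cationic boron Lewis acid), gives (3aS,7aR)-5-(tert-butyldimethylsilyloxy)-2,3,3a,4,7,7a-hexahydro-1H-inden-1-one F2. The Wittig conditions of step 8 give tert-butyldimethyl{[(3aS,7aR)-1-methylidene-2,3,3a,4,7,7a-hexahydro-1H-inden-5-yl]oxy}silane F3, and the ring expansion of step 9 gives (3aS,8aR)-6-methyl-1-methylidene-2,3,3a,4,8,8a-hexahydroazulen-5(1H)-one F4. Two rounds of kinetic α′-deprotonation and methylation (LiN(i-Pr)2, MeI, THF, −78 °C, at the only α′ position of the cross-conjugated enolate) install the gem-dimethyl group, and the route is rejoined at 16.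

Step 9 (carbenoid ring expansion). Only the cyclopropane isomer with chlorine cis to the six-membered ring can open, and the carbenoid may also touch the exocyclic alkene. The fallback sets out from 14. Dibromocarbene (CHBr3, KOt-Bu, pentane, −20 °C) gives the gem-dibromocyclopropane adduct of 14 F5, in which one bromine is necessarily on the productive side. Warming with pyridine in toluene opens it to (3aR,8aR)-6-bromo-4,4-dimethyl-1-methylidene-2,3,3a,4,8,8a-hexahydroazulen-5(1H)-one F6. Suzuki–Miyaura methylation of this α-bromo enone (trimethylboroxine, Pd(dppf)Cl2, K2CO3, dioxane, 80 °C) comes back to the route at 16.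

Step 10 (fragment union). The carbonyl of 16 sits between a quaternary carbon and a methyl-bearing alkene carbon, so the alkyllithium may deprotonate the γ-methylene or fail to add. The fallback avoids carbonyl addition; it sets out from 16 and 8.
- Conjugate reduction of 16 with Li[HB(s-Bu)3] and trapping of the enolate with PhNTf2 gives (3aR,8aR)-4,4,6-trimethyl-1-methylidene-1,2,3,3a,4,7,8,8a-octahydroazulen-5-yl trifluoromethanesulfonate F7.
- Compound 8 is lithiated as in step 10 and transmetalated with ZnCl2 to the alkylzinc chloride of the left half F8.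
- Negishi coupling (Pd(dppf)Cl2, THF, 50 °C) gives the tetrasubstituted alkene, the 7-deoxo analogue of 19 F9.
- Mukaiyama hydration as in step 12 (without fluoride) gives the 7-deoxo analogue of 20 F10.
- Allylic oxidation of the ring methylene next to the methyl-bearing alkene carbon (CrO3·3,5-dimethylpyrazole, CH2Cl2, −20 °C) returns to the route at 20, which the fluoride treatment of step 12 converts to 21. The weak point here is selectivity between the ring and side-chain allylic methylenes.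

**Further compounds**

F1 | step 7 | tert-butyl(buta-1,3-dien-2-yloxy)dimethylsilane | C=CC(=C)O[Si](C)(C)C(C)(C)C
F2 | step 7 | (3aS,7aR)-5-(tert-butyldimethylsilyloxy)-2,3,3a,4,7,7a-hexahydro-1H-inden-1-one | C1=C(O[Si](C)(C)C(C)(C)C)C[C@@H]2CCC(=O)[C@@H]2C1
F3 | step 7 | tert-butyldimethyl{[(3aS,7aR)-1-methylidene-2,3,3a,4,7,7a-hexahydro-1H-inden-5-yl]oxy}silane | C1=C(O[Si](C)(C)C(C)(C)C)C[C@@H]2CCC(=C)[C@@H]2C1
F4 | step 7 | (3aS,8aR)-6-methyl-1-methylidene-2,3,3a,4,8,8a-hexahydroazulen-5(1H)-one | O=C1C(C)=CC[C@H]2C(=C)CC[C@H]2C1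
F5 | step 9 | dibromocarbene adduct of 14 across the silyl enol ether (1-silyloxy-7,7-dibromobicyclo[4.1.0]heptane unit, ring-fusion centres as in 14) | BrC1(Br)C2C[C@H]3C(=C)CC[C@H]3C(C)(C)C12O[Si](C)(C)C(C)(C)C
F6 | step 9 | (3aR,8aR)-6-bromo-4,4-dimethyl-1-methylidene-2,3,3a,4,8,8a-hexahydroazulen-5(1H)-one | O=C1C(Br)=CC[C@H]2C(=C)CC[C@H]2C1(C)C
F7 | step 10 | (3aR,8aR)-4,4,6-trimethyl-1-methylidene-1,2,3,3a,4,7,8,8a-octahydroazulen-5-yl trifluoromethanesulfonate | CC1=C(OS(=O)(=O)C(F)(F)F)C(C)(C)[C@@H]2CCC(=C)[C@@H]2CC1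
F8 | step 10 | alkylzinc chloride of the left half (2-(chlorozincio)ethyl chain in place of the 2-(phenylsulfanyl)ethyl chain of 8, lithium 7-alkoxide) | Cl[Zn]CC[C@@H]2[C@@]3(C)CC[C@@H](O[Si](C)(C)C(C)(C)C)C(C)(C)O[C@@H]3CC[C@]2(C)O[Li]
F9 | step 10 | (3R,5aR,6R,7S,9aR)-3-(tert-butyldimethylsilyloxy)-6-{2-[(3aR,8aR)-4,4,6-trimethyl-1-methylidene-1,2,3,3a,4,7,8,8a-octahydroazulen-5-yl]ethyl}-2,2,5a,7-tetramethyldecahydro-1-benzoxepin-7-ol | CC1=C(CC[C@@H]2[C@@]3(C)CC[C@@H](O[Si](C)(C)C(C)(C)C)C(C)(C)O[C@@H]3CC[C@]2(C)O)C(C)(C)[C@@H]2CCC(=C)[C@@H]2CC1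
F10 | step 10 | (3R,5aR,6R,7S,9aR)-3-(tert-butyldimethylsilyloxy)-6-{2-[(1R,3aR,8aR)-1-hydroxy-1,4,4,6-tetramethyl-1,2,3,3a,4,7,8,8a-octahydroazulen-5-yl]ethyl}-2,2,5a,7-tetramethyldecahydro-1-benzoxepin-7-ol | CC1=C(CC[C@@H]2[C@@]3(C)CC[C@@H](O[Si](C)(C)C(C)(C)C)C(C)(C)O[C@@H]3CC[C@]2(C)O)C(C)(C)[C@@H]2CC[C@@](C)(O)[C@@H]2CC1
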